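**Retrosynthetic overview**

1. Target 28 ⇐ diol 27 (oxidation of the primary alcohol) ⇐ alkene 26 ⇐ ketone 25 (Wittig methylenation) ⇐ acid 22 + alkylzinc 24 (acylative Negishi coupling; the cyclohexene ring is bought in 1).
2. Acid 22 ⇐ 1,2-dioxane 21 ⇐ 3,6-dihydro-1,2-dioxine 20 ⇐ (5Z,7E)-diene 19 + singlet oxygen; this [4+2] cycloaddition makes the only ring formed in the route and both peroxide carbons at once.
3. Diene 19 ⇐ sulfone 8 (from the Roche ester 4) + (Z)-enal 17 (Julia–Kocienski); 17 ⇐ zinc reagent 16 (from (R)-α-hydroxy-γ-butyrolactone 13) + (Z)-3-iodobut-2-enal 12 (Negishi, retention).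
4. Stereocentres: the carbinol comes from 13 and the methyl-bearing carbon from 4; the Z trisubstituted alkene puts the methyl group "outside", and the allylic methyl-bearing centre directs the face of oxygen attack.
5. Ring order: 1,2-dioxine (step 13), then saturated 1,2-dioxane (step 14); no other ring is made.

Assumption: 1, 4, 9 and 13 are bought; PT = 1-phenyl-1H-tetrazol-5-yl, TBS = tert-butyldimethylsilyl, TBDPS = tert-butyldiphenylsilyl, dppf = 1,1'-bis(diphenylphosphino)ferrocene.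

**Route**

Step 1
Reactants: 1 2-(2,6,6-trimethylcyclohex-1-en-1-yl)acetaldehyde
Product: 2 2-(2,6,6-trimethylcyclohex-1-en-1-yl)ethan-1-ol
Conditions: NaBH4, MeOH, 0 °C
Reagents that add atoms: none
Why: Hydride reduction of the aldehyde with NaBH4 leaves the tetrasubstituted alkene untouched.

Step 2
Reactants: 2 2-(2,6,6-trimethylcyclohex-1-en-1-yl)ethan-1-ol
Product: 3 2-(2-iodoethyl)-1,3,3-trimethylcyclohex-1-ene
Conditions: I2, PPh3, imidazole, CH2Cl2, 0 °C to rt
Reagents that add atoms: iodine, I-I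
Why: Appel-type iodination (Garegg–Samuelsson conditions) replaces the primary hydroxyl by SN2 attack of iodide on the oxyphosphonium ion.

Step 3
Reactants: 4 methyl (2S)-3-hydroxy-2-methylpropanoate
Product: 5 methyl (2S)-3-[(tert-butyldimethylsilyl)oxy]-2-methylpropanoate
Conditions: TBSCl, imidazole, DMF, rt
Reagents that add atoms: tert-butyldimethylsilyl chloride, CC(C)(C)[Si](C)(C)Cl
Why: Silyl ether protection of the primary alcohol does not touch the stereocentre and frees the ester carbon for the next steps.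

Step 4
Reactants: 5 methyl (2S)-3-[(tert-butyldimethylsilyl)oxy]-2-methylpropanoate
Product: 6 (2R)-3-[(tert-butyldimethylsilyl)oxy]-2-methylpropan-1-ol
Conditions: i-Bu2AlH (2.2 equiv), CH2Cl2, −78 to 0 °C; Rochelle salt work-up
Reagents that add atoms: none
Why: Ester reduction with i-Bu2AlH gives the primary alcohol without epimerisation (the descriptor changes only through the priority rules).

Step 5
Reactants: 6 (2R)-3-[(tert-butyldimethylsilyl)oxy]-2-methylpropan-1-ol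
Product: 7 5-{[(2S)-3-[(tert-butyldimethylsilyl)oxy]-2-methylpropyl]sulfanyl}-1-phenyl-1H-tetrazole
Conditions: 1-phenyl-1H-tetrazole-5-thiol, PPh3, diisopropyl azodicarboxylate, THF, 0 °C to rt
Reagents that add atoms: 1-phenyl-1H-tetrazole-5-thiol, Sc1nnnn1-c1ccccc1
Why: Mitsunobu thioetherification at the primary carbon installs the tetrazolyl sulfide needed for the later olefination.

Step 6
Reactants: 7 5-{[(2S)-3-[(tert-butyldimethylsilyl)oxy]-2-methylpropyl]sulfanyl}-1-phenyl-1H-tetrazole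
Product: 8 5-{[(2S)-3-[(tert-butyldimethylsilyl)oxy]-2-methylpropyl]sulfonyl}-1-phenyl-1H-tetrazole
Conditions: (NH4)6Mo7O24·4H2O (10 mol %), H2O2 (30 % aq), EtOH, 0 °C to rt
Reagents that add atoms: hydrogen peroxide, OO
Why: Molybdate-catalysed oxidation takes the sulfide to the sulfone under conditions that the silyl ether survives.

Step 7
Reactants: 9 but-2-yn-1-ol
Product: 11 (2Z)-3-iodobut-2-en-1-ol, via cyclic alkenylalanate 10 (not isolated)
Conditions: NaAlH2(OCH2CH2OMe)2, THF, 0 °C to rt; then I2, −78 °C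
Reagents that add atoms: iodine, I-I
Why: Hydroxyl-directed trans-hydroalumination of the propargylic alcohol puts aluminium on C3 in a five-membered ring, and iodinolysis with retention gives the Z vinyl iodide.

Step 8
Reactants: 11 (2Z)-3-iodobut-2-en-1-ol
Product: 12 (2Z)-3-iodobut-2-enal
Conditions: MnO2, CH2Cl2, rt, dark; used directly
Reagents that add atoms: none
Why: Allylic oxidation with MnO2 is neutral and keeps the Z geometry of the β-iodo enal.

Step 9
Reactants: 13 (3R)-3-hydroxyoxolan-2-one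
Product: 14 ethyl (2R)-4-bromo-2-hydroxybutanoate
Conditions: HBr (gas), EtOH, 0 °C to rt
Reagents that add atoms: hydrogen bromide, Br; ethanol, CCO
Why: Acid-mediated lactone opening (bromide attacks the O–CH2 carbon by SN2, ethanol esterifies the acid) leaves the carbinol stereocentre untouched.

Step 10
Reactants: 14 ethyl (2R)-4-bromo-2-hydroxybutanoate
Product: 15 ethyl (2R)-4-bromo-2-[(tert-butyldiphenylsilyl)oxy]butanoate
Conditions: TBDPSCl, imidazole, 4-(dimethylamino)pyridine (cat), DMF, rt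
Reagents that add atoms: tert-butyldiphenylsilyl chloride, CC(C)(C)[Si](Cl)(c1ccccc1)c1ccccc1
Why: Silyl ether protection with the robust TBDPS group shields the carbinol through all later steps and lets the primary TBS ether be told apart at the end.

Step 11
Reactants: 15 ethyl (2R)-4-bromo-2-[(tert-butyldiphenylsilyl)oxy]butanoate and 12 (2Z)-3-iodobut-2-enal
Product: 17 ethyl (2R,5Z)-2-[(tert-butyldiphenylsilyl)oxy]-5-methyl-7-oxohept-5-enoate, via alkylzinc bromide 16 (not isolated)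
Conditions: Zn dust, LiCl, THF, 50 °C; then 12, PdCl2(dppf) (3 mol %), THF, 0 °C to rt
Reagents that add atoms: none
Why: LiCl-assisted zinc insertion followed by Negishi cross-coupling replaces iodine with retention, so the chain ends up cis to the aldehyde carbon in the Z trisubstituted enal while ester and aldehyde are tolerated.

Step 12
Reactants: 8 5-{[(2S)-3-[(tert-butyldimethylsilyl)oxy]-2-methylpropyl]sulfonyl}-1-phenyl-1H-tetrazole and 17 ethyl (2R,5Z)-2-[(tert-butyldiphenylsilyl)oxy]-5-methyl-7-oxohept-5-enoate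
Product: 19 ethyl (2R,5Z,7E,9R)-10-[(tert-butyldimethylsilyl)oxy]-2-[(tert-butyldiphenylsilyl)oxy]-5,9-dimethyldeca-5,7-dienoate, via potassium sulfonyl carbanion 18 (not isolated)
Conditions: KN(SiMe3)2, 1,2-dimethoxyethane, −60 °C; then 17, −60 °C to rt
Reagents that add atoms: none
Why: Julia–Kocienski olefination of the tetrazolyl sulfone gives the new disubstituted alkene E-selectively without touching the Z alkene or the stereocentre β to sulfur.

Step 13
Reactants: 19 ethyl (2R,5Z,7E,9R)-10-[(tert-butyldimethylsilyl)oxy]-2-[(tert-butyldiphenylsilyl)oxy]-5,9-dimethyldeca-5,7-dienoate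
Product: 20 ethyl (2R)-2-[(tert-butyldiphenylsilyl)oxy]-4-[(3R,6S)-6-{(2S)-1-[(tert-butyldimethylsilyl)oxy]propan-2-yl}-3-methyl-3,6-dihydro-1,2-dioxin-3-yl]butanoate
Conditions: O2, 5,10,15,20-tetraphenylporphyrin (1 mol %), visible light, CH2Cl2, −40 °C
Reagents that add atoms: dioxygen, O=O
Why: Singlet oxygen adds suprafacially to the s-cis diene ([4+2] cycloaddition) so the two outside groups (ring methyl and branched side chain) become cis, and it attacks the face opposite the CH2OTBS arm of the allylic stereocentre in the conformer with its hydrogen in the diene plane, which sets both peroxide carbons from the Roche-derived centre; selectivity is expected to be moderate and the minor facial isomer and ene by-products are removed by chromatography.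

Step 14
Reactants: 20 ethyl (2R)-2-[(tert-butyldiphenylsilyl)oxy]-4-[(3R,6S)-6-{(2S)-1-[(tert-butyldimethylsilyl)oxy]propan-2-yl}-3-methyl-3,6-dihydro-1,2-dioxin-3-yl]butanoate
Product: 21 ethyl (2R)-2-[(tert-butyldiphenylsilyl)oxy]-4-[(3S,6S)-6-{(2S)-1-[(tert-butyldimethylsilyl)oxy]propan-2-yl}-3-methyl-1,2-dioxan-3-yl]butanoate
Conditions: KO2CN=NCO2K, AcOH, MeOH–CH2Cl2, 0 °C to rt
Reagents that add atoms: none
Why: Diimide reduction transfers H2 to the cis ring alkene in a concerted way and spares the O–O bond that catalytic hydrogenation would cleave; no other alkene is present yet.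

Step 15
Reactants: 21 ethyl (2R)-2-[(tert-butyldiphenylsilyl)oxy]-4-[(3S,6S)-6-{(2S)-1-[(tert-butyldimethylsilyl)oxy]propan-2-yl}-3-methyl-1,2-dioxan-3-yl]butanoate
Product: 22 (2R)-2-[(tert-butyldiphenylsilyl)oxy]-4-[(3S,6S)-6-{(2S)-1-[(tert-butyldimethylsilyl)oxy]propan-2-yl}-3-methyl-1,2-dioxan-3-yl]butanoic acid
Conditions: LiOH·H2O, THF–MeOH–H2O, 0 °C to rt; then aq HCl to pH 3
Reagents that add atoms: lithium hydroxide, [Li+].[OH-]
Why: Saponification of the ethyl ester is safe because the dialkyl peroxide has no acidifying group next to its C–H and both silyl ethers resist hydroxide.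

Step 16
Reactants: 22 (2R)-2-[(tert-butyldiphenylsilyl)oxy]-4-[(3S,6S)-6-{(2S)-1-[(tert-butyldimethylsilyl)oxy]propan-2-yl}-3-methyl-1,2-dioxan-3-yl]butanoic acid and 3 2-(2-iodoethyl)-1,3,3-trimethylcyclohex-1-ene
Product: 25 (4R)-4-[(tert-butyldiphenylsilyl)oxy]-6-[(3S,6S)-6-{(2S)-1-[(tert-butyldimethylsilyl)oxy]propan-2-yl}-3-methyl-1,2-dioxan-3-yl]-1-(2,6,6-trimethylcyclohex-1-en-1-yl)hexan-3-one, via acid chloride 23 (not isolated), via alkylzinc iodide 24 (not isolated)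
Conditions: 22, 1-chloro-N,N,2-trimethylprop-1-en-1-amine, CH2Cl2, 0 °C to rt; separately 3, Zn dust, LiCl, THF, 40 °C; then combine, Pd(PPh3)4 (5 mol %), THF, 0 °C to rt
Reagents that add atoms: none
Why: Neutral acid chloride formation and acylative Negishi coupling with the mild alkylzinc reagent give the ketone without attacking the peroxide, which organolithium or Grignard reagents would cleave.

Step 17
Reactants: 25 (4R)-4-[(tert-butyldiphenylsilyl)oxy]-6-[(3S,6S)-6-{(2S)-1-[(tert-butyldimethylsilyl)oxy]propan-2-yl}-3-methyl-1,2-dioxan-3-yl]-1-(2,6,6-trimethylcyclohex-1-en-1-yl)hexan-3-one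
Product: 26 tert-butyl({(3R)-1-[(3S,6S)-6-{(2S)-1-[(tert-butyldimethylsilyl)oxy]propan-2-yl}-3-methyl-1,2-dioxan-3-yl]-4-methylidene-6-(2,6,6-trimethylcyclohex-1-en-1-yl)hexan-3-yl}oxy)diphenylsilane
Conditions: Ph3PCH3Br, KN(SiMe3)2, THF, 0 °C; then 25, −78 to 0 °C
Reagents that add atoms: methyltriphenylphosphonium bromide, C[P+](c1ccccc1)(c1ccccc1)c1ccccc1.[Br-]
Why: Wittig methylenation of the α-silyloxy ketone with the small unstabilised ylide at low temperature builds the 1,1-disubstituted alkene before the ketone can enolise and epimerise the carbinol carbon.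

Step 18
Reactants: 26 tert-butyl({(3R)-1-[(3S,6S)-6-{(2S)-1-[(tert-butyldimethylsilyl)oxy]propan-2-yl}-3-methyl-1,2-dioxan-3-yl]-4-methylidene-6-(2,6,6-trimethylcyclohex-1-en-1-yl)hexan-3-yl}oxy)diphenylsilane
Product: 27 (2S)-2-[(3S,6R)-6-[(3R)-3-hydroxy-4-methylidene-6-(2,6,6-trimethylcyclohex-1-en-1-yl)hexyl]-6-methyl-1,2-dioxan-3-yl]propan-1-ol
Conditions: Bu4NF, AcOH, THF, 0 °C to rt
Reagents that add atoms: none
Why: Buffered fluoride desilylation removes both silyl ethers while the acetic acid buffer keeps the medium too weakly basic for Kornblum–DeLaMare cleavage of the peroxide.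

Step 19
Reactants: 27 (2S)-2-[(3S,6R)-6-[(3R)-3-hydroxy-4-methylidene-6-(2,6,6-trimethylcyclohex-1-en-1-yl)hexyl]-6-methyl-1,2-dioxan-3-yl]propan-1-ol
Product: 28 (2R)-2-[(3S,6R)-6-[(3R)-3-hydroxy-4-methylidene-6-(2,6,6-trimethylcyclohex-1-en-1-yl)hexyl]-6-methyl-1,2-dioxan-3-yl]propanoic acid
Conditions: 2,2,6,6-tetramethylpiperidin-1-oxyl (20 mol %), PhI(OAc)2 (2.2 equiv), MeCN–aq phosphate buffer pH 7, rt
Reagents that add atoms: water, O
Why: The oxoammonium oxidation (Epp–Widlanski conditions) takes the unhindered primary alcohol to the acid faster than it touches the hindered secondary allylic alcohol, and its near-neutral medium avoids β-elimination of the peroxide from the intermediate aldehyde.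

**Compound list**

The spatial arrangement at every stereocentre is the same from 19 or 20 onwards; the CIP letters at the quaternary peroxide carbon and at the methyl-bearing carbon change only because substituent priorities change.

1 | 2-(2,6,6-trimethylcyclohex-1-en-1-yl)acetaldehyde | CC1=C(CC=O)C(C)(C)CCC1 | starting material
2 | 2-(2,6,6-trimethylcyclohex-1-en-1-yl)ethan-1-ol | CC1=C(CCO)C(C)(C)CCC1 | intermediate
3 | 2-(2-iodoethyl)-1,3,3-trimethylcyclohex-1-ene | CC1=C(CCI)C(C)(C)CCC1 | intermediate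
4 | methyl (2S)-3-hydroxy-2-methylpropanoate | COC(=O)[C@@H](C)CO | starting material
5 | methyl (2S)-3-[(tert-butyldimethylsilyl)oxy]-2-methylpropanoate | COC(=O)[C@@H](C)CO[Si](C)(C)C(C)(C)C | intermediate
6 | (2R)-3-[(tert-butyldimethylsilyl)oxy]-2-methylpropan-1-ol | OC[C@@H](C)CO[Si](C)(C)C(C)(C)C | intermediate
7 | 5-{[(2S)-3-[(tert-butyldimethylsilyl)oxy]-2-methylpropyl]sulfanyl}-1-phenyl-1H-tetrazole | c1ccccc1-n1nnnc1SC[C@@H](C)CO[Si](C)(C)C(C)(C)C | intermediate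
8 | 5-{[(2S)-3-[(tert-butyldimethylsilyl)oxy]-2-methylpropyl]sulfonyl}-1-phenyl-1H-tetrazole | c1ccccc1-n1nnnc1S(=O)(=O)C[C@@H](C)CO[Si](C)(C)C(C)(C)C | intermediate
9 | but-2-yn-1-ol | CC#CCO | starting material
10 | sodium 2,2-bis(2-methoxyethoxy)-3-methyl-2,5-dihydro-1,2-oxaaluminol-2-uide (cyclic alkenylalanate) | [Na+].CC1=CCO[Al-]1(OCCOC)OCCOC | intermediate
11 | (2Z)-3-iodobut-2-en-1-ol | C/C(I)=C/CO | intermediate
12 | (2Z)-3-iodobut-2-enal | C/C(I)=C/C=O | intermediate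
13 | (3R)-3-hydroxyoxolan-2-one | O=C1[C@H](O)CCO1 | starting material
14 | ethyl (2R)-4-bromo-2-hydroxybutanoate | CCOC(=O)[C@H](O)CCBr | intermediate
15 | ethyl (2R)-4-bromo-2-[(tert-butyldiphenylsilyl)oxy]butanoate | CCOC(=O)[C@H](O[Si](c1ccccc1)(c1ccccc1)C(C)(C)C)CCBr | intermediate
16 | bromo{(3R)-3-[(tert-butyldiphenylsilyl)oxy]-4-ethoxy-4-oxobutyl}zinc | CCOC(=O)[C@H](O[Si](c1ccccc1)(c1ccccc1)C(C)(C)C)CC[Zn]Br | intermediate
17 | ethyl (2R,5Z)-2-[(tert-butyldiphenylsilyl)oxy]-5-methyl-7-oxohept-5-enoate | CCOC(=O)[C@H](O[Si](c1ccccc1)(c1ccccc1)C(C)(C)C)CC/C(C)=C\C=O | intermediate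
18 | potassium (2S)-3-[(tert-butyldimethylsilyl)oxy]-2-methyl-1-[(1-phenyl-1H-tetrazol-5-yl)sulfonyl]propan-1-ide | [K+].c1ccccc1-n1nnnc1S(=O)(=O)[CH-][C@@H](C)CO[Si](C)(C)C(C)(C)C | intermediate
19 | ethyl (2R,5Z,7E,9R)-10-[(tert-butyldimethylsilyl)oxy]-2-[(tert-butyldiphenylsilyl)oxy]-5,9-dimethyldeca-5,7-dienoate | CCOC(=O)[C@H](O[Si](c1ccccc1)(c1ccccc1)C(C)(C)C)CC/C(C)=C\C=C\[C@@H](C)CO[Si](C)(C)C(C)(C)C | intermediate
20 | ethyl (2R)-2-[(tert-butyldiphenylsilyl)oxy]-4-[(3R,6S)-6-{(2S)-1-[(tert-butyldimethylsilyl)oxy]propan-2-yl}-3-methyl-3,6-dihydro-1,2-dioxin-3-yl]butanoate | CCOC(=O)[C@H](O[Si](c1ccccc1)(c1ccccc1)C(C)(C)C)CC[C@]1(C)C=C[C@@H]([C@@H](C)CO[Si](C)(C)C(C)(C)C)OO1 | intermediate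
21 | ethyl (2R)-2-[(tert-butyldiphenylsilyl)oxy]-4-[(3S,6S)-6-{(2S)-1-[(tert-butyldimethylsilyl)oxy]propan-2-yl}-3-methyl-1,2-dioxan-3-yl]butanoate | CCOC(=O)[C@H](O[Si](c1ccccc1)(c1ccccc1)C(C)(C)C)CC[C@]1(C)CC[C@@H]([C@@H](C)CO[Si](C)(C)C(C)(C)C)OO1 | intermediate
22 | (2R)-2-[(tert-butyldiphenylsilyl)oxy]-4-[(3S,6S)-6-{(2S)-1-[(tert-butyldimethylsilyl)oxy]propan-2-yl}-3-methyl-1,2-dioxan-3-yl]butanoic acid | OC(=O)[C@H](O[Si](c1ccccc1)(c1ccccc1)C(C)(C)C)CC[C@]1(C)CC[C@@H]([C@@H](C)CO[Si](C)(C)C(C)(C)C)OO1 | intermediate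
23 | (2R)-2-[(tert-butyldiphenylsilyl)oxy]-4-[(3S,6S)-6-{(2S)-1-[(tert-butyldimethylsilyl)oxy]propan-2-yl}-3-methyl-1,2-dioxan-3-yl]butanoyl chloride | ClC(=O)[C@H](O[Si](c1ccccc1)(c1ccccc1)C(C)(C)C)CC[C@]1(C)CC[C@@H]([C@@H](C)CO[Si](C)(C)C(C)(C)C)OO1 | intermediate
24 | iodo[2-(2,6,6-trimethylcyclohex-1-en-1-yl)ethyl]zinc | CC1=C(CC[Zn]I)C(C)(C)CCC1 | intermediate
25 | (4R)-4-[(tert-butyldiphenylsilyl)oxy]-6-[(3S,6S)-6-{(2S)-1-[(tert-butyldimethylsilyl)oxy]propan-2-yl}-3-methyl-1,2-dioxan-3-yl]-1-(2,6,6-trimethylcyclohex-1-en-1-yl)hexan-3-one | O=C(CCC1=C(C)CCCC1(C)C)[C@H](O[Si](c1ccccc1)(c1ccccc1)C(C)(C)C)CC[C@]1(C)CC[C@@H]([C@@H](C)CO[Si](C)(C)C(C)(C)C)OO1 | intermediate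
26 | tert-butyl({(3R)-1-[(3S,6S)-6-{(2S)-1-[(tert-butyldimethylsilyl)oxy]propan-2-yl}-3-methyl-1,2-dioxan-3-yl]-4-methylidene-6-(2,6,6-trimethylcyclohex-1-en-1-yl)hexan-3-yl}oxy)diphenylsilane | C=C(CCC1=C(C)CCCC1(C)C)[C@H](O[Si](c1ccccc1)(c1ccccc1)C(C)(C)C)CC[C@]1(C)CC[C@@H]([C@@H](C)CO[Si](C)(C)C(C)(C)C)OO1 | intermediate
27 | (2S)-2-[(3S,6R)-6-[(3R)-3-hydroxy-4-methylidene-6-(2,6,6-trimethylcyclohex-1-en-1-yl)hexyl]-6-methyl-1,2-dioxan-3-yl]propan-1-ol | C=C(CCC1=C(C)CCCC1(C)C)[C@H](O)CC[C@]1(C)CC[C@@H]([C@@H](C)CO)OO1 | intermediate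
28 | (2R)-2-[(3S,6R)-6-[(3R)-3-hydroxy-4-methylidene-6-(2,6,6-trimethylcyclohex-1-en-1-yl)hexyl]-6-methyl-1,2-dioxan-3-yl]propanoic acid | C=C(CCC1=C(C)CCCC1(C)C)[C@H](O)CC[C@]1(C)CC[C@@H]([C@@H](C)C(=O)O)OO1 | target

**Step count and risks**

Total steps: 19. Longest linear sequence: 12 steps (4 to 28 through steps 3–6 and 12–19).

Most likely to fail, first: step 13. The trisubstituted diene terminus can divert singlet oxygen into ene reactions, the addition may not be fully stereospecific at the quaternary carbon, and the facial bias from the allylic centre is only moderate. The fallback replaces the cycloaddition by a stereospecific ionic ring closure; it sets out from alcohol 6 and alkylzinc bromide 16 and comes back at dioxane ester 21. Dess–Martin oxidation of 6 gives (2S)-3-[(tert-butyldimethylsilyl)oxy]-2-methylpropanal F1. Chelation-controlled addition of tributyl(buta-2,3-dien-2-yl)stannane (Me2AlCl, CH2Cl2, −78 °C) gives the anti alcohol (2S,3R)-1-[(tert-butyldimethylsilyl)oxy]-2-methylhept-5-yn-3-ol F2, and MsCl with Et3N turns it into (2S,3R)-1-[(tert-butyldimethylsilyl)oxy]-2-methylhept-5-yn-3-yl methanesulfonate F3. Syn hydrozirconation with Cp2Zr(H)Cl gives chlorobis(cyclopentadienyl)[(2E,5R,6S)-7-[(tert-butyldimethylsilyl)oxy]-5-(methanesulfonyloxy)-6-methylhept-2-en-2-yl]zirconium F4, which iodine converts into (2S,3R,5E)-1-[(tert-butyldimethylsilyl)oxy]-6-iodo-2-methylhept-5-en-3-yl methanesulfonate F5. Negishi coupling of this iodide with 16 (PdCl2(dppf), THF) gives ethyl (2R,5E,8R,9S)-10-[(tert-butyldimethylsilyl)oxy]-2-[(tert-butyldiphenylsilyl)oxy]-8-(methanesulfonyloxy)-5,9-dimethyldec-5-enoate F6. SN2 displacement of the mesylate by hydroperoxide with inversion (H2O2, CsOH·H2O, DMF, 0 °C to rt) gives ethyl (2R,5E,8S,9S)-10-[(tert-butyldimethylsilyl)oxy]-2-[(tert-butyldiphenylsilyl)oxy]-8-hydroperoxy-5,9-dimethyldec-5-enoate F7. Cycloperoxymercuration (Hg(OAc)2, HClO4 cat, CH2Cl2) closes the ring in the 6-endo Markovnikov sense by anti addition through a chair with the side chain equatorial, so the E alkene forces the long chain equatorial and the methyl group axial. This gives ethyl (2R)-4-[(3R,4S,6S)-4-(acetoxymercurio)-6-{(2S)-1-[(tert-butyldimethylsilyl)oxy]propan-2-yl}-3-methyl-1,2-dioxan-3-yl]-2-[(tert-butyldiphenylsilyl)oxy]butanoate F8, and NaBH4 in aqueous NaOH at 0 °C removes the mercury to give 21. The weak point of this detour is the hydroperoxide displacement on a hindered mesylate in the presence of the ester.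

Second: step 17. The basic ylide may enolise the hindered α-silyloxy ketone or attack the peroxide C–H. The fallback builds the alkene by cross-coupling instead of olefination; it sets out from acid 22 (through acid chloride 23) and comes back at alkene 26. Coupling of 23 with MeZnCl (Pd(PPh3)4, THF) gives (3R)-3-[(tert-butyldiphenylsilyl)oxy]-5-[(3S,6S)-6-{(2S)-1-[(tert-butyldimethylsilyl)oxy]propan-2-yl}-3-methyl-1,2-dioxan-3-yl]pentan-2-one F9. Kinetic enolisation on the methyl side and trapping (KN(SiMe3)2, N-phenylbis(trifluoromethanesulfonimide), THF, −78 °C) gives (3R)-3-[(tert-butyldiphenylsilyl)oxy]-5-[(3S,6S)-6-{(2S)-1-[(tert-butyldimethylsilyl)oxy]propan-2-yl}-3-methyl-1,2-dioxan-3-yl]pent-1-en-2-yl trifluoromethanesulfonate F10. Negishi coupling of this triflate with alkylzinc iodide 24 (Pd(PPh3)4, THF) gives 26.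

Third: step 19. The secondary allylic alcohol may be over-oxidised, and the intermediate β-peroxy aldehyde can eliminate. The fallback changes the order so that the oxidation is run with the carbinol still protected; it sets out from bis-silyl ether 26 and comes back at target 28. Selective cleavage of the primary TBS ether (HF·pyridine, pyridine, THF, 0 °C) gives (2S)-2-[(3S,6S)-6-{(3R)-3-[(tert-butyldiphenylsilyl)oxy]-4-methylidene-6-(2,6,6-trimethylcyclohex-1-en-1-yl)hexyl}-6-methyl-1,2-dioxan-3-yl]propan-1-ol F11. The same oxoammonium oxidation then gives (2R)-2-[(3S,6S)-6-{(3R)-3-[(tert-butyldiphenylsilyl)oxy]-4-methylidene-6-(2,6,6-trimethylcyclohex-1-en-1-yl)hexyl}-6-methyl-1,2-dioxan-3-yl]propanoic acid F12, and Bu4NF buffered with AcOH removes the TBDPS group to give 28.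

**Further compounds**

F1 | step 13 | (2S)-3-[(tert-butyldimethylsilyl)oxy]-2-methylpropanal | O=C[C@@H](C)CO[Si](C)(C)C(C)(C)C
F2 | step 13 | (2S,3R)-1-[(tert-butyldimethylsilyl)oxy]-2-methylhept-5-yn-3-ol | CC#CC[C@H]([C@@H](C)CO[Si](C)(C)C(C)(C)C)O
F3 | step 13 | (2S,3R)-1-[(tert-butyldimethylsilyl)oxy]-2-methylhept-5-yn-3-yl methanesulfonate | CC#CC[C@H]([C@@H](C)CO[Si](C)(C)C(C)(C)C)OS(C)(=O)=O
F4 | step 13 | chlorobis(cyclopentadienyl)[(2E,5R,6S)-7-[(tert-butyldimethylsilyl)oxy]-5-(methanesulfonyloxy)-6-methylhept-2-en-2-yl]zirconium | C/C(=C\C[C@H]([C@@H](C)CO[Si](C)(C)C(C)(C)C)OS(C)(=O)=O)[Zr](Cl)(C1C=CC=C1)C1C=CC=C1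
F5 | step 13 | (2S,3R,5E)-1-[(tert-butyldimethylsilyl)oxy]-6-iodo-2-methylhept-5-en-3-yl methanesulfonate | C/C(I)=C\C[C@H]([C@@H](C)CO[Si](C)(C)C(C)(C)C)OS(C)(=O)=O
F6 | step 13 | ethyl (2R,5E,8R,9S)-10-[(tert-butyldimethylsilyl)oxy]-2-[(tert-butyldiphenylsilyl)oxy]-8-(methanesulfonyloxy)-5,9-dimethyldec-5-enoate | CCOC(=O)[C@H](O[Si](c1ccccc1)(c1ccccc1)C(C)(C)C)CC/C(C)=C/C[C@H]([C@@H](C)CO[Si](C)(C)C(C)(C)C)OS(C)(=O)=O
F7 | step 13 | ethyl (2R,5E,8S,9S)-10-[(tert-butyldimethylsilyl)oxy]-2-[(tert-butyldiphenylsilyl)oxy]-8-hydroperoxy-5,9-dimethyldec-5-enoate | CCOC(=O)[C@H](O[Si](c1ccccc1)(c1ccccc1)C(C)(C)C)CC/C(C)=C/C[C@@H]([C@@H](C)CO[Si](C)(C)C(C)(C)C)OO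
F8 | step 13 | ethyl (2R)-4-[(3R,4S,6S)-4-(acetoxymercurio)-6-{(2S)-1-[(tert-butyldimethylsilyl)oxy]propan-2-yl}-3-methyl-1,2-dioxan-3-yl]-2-[(tert-butyldiphenylsilyl)oxy]butanoate | CCOC(=O)[C@H](O[Si](c1ccccc1)(c1ccccc1)C(C)(C)C)CC[C@]1(C)[C@@H]([Hg]OC(C)=O)C[C@@H]([C@@H](C)CO[Si](C)(C)C(C)(C)C)OO1
F9 | step 17 | (3R)-3-[(tert-butyldiphenylsilyl)oxy]-5-[(3S,6S)-6-{(2S)-1-[(tert-butyldimethylsilyl)oxy]propan-2-yl}-3-methyl-1,2-dioxan-3-yl]pentan-2-one | CC(=O)[C@H](O[Si](c1ccccc1)(c1ccccc1)C(C)(C)C)CC[C@]1(C)CC[C@@H]([C@@H](C)CO[Si](C)(C)C(C)(C)C)OO1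
F10 | step 17 | (3R)-3-[(tert-butyldiphenylsilyl)oxy]-5-[(3S,6S)-6-{(2S)-1-[(tert-butyldimethylsilyl)oxy]propan-2-yl}-3-methyl-1,2-dioxan-3-yl]pent-1-en-2-yl trifluoromethanesulfonate | C=C(OS(=O)(=O)C(F)(F)F)[C@H](O[Si](c1ccccc1)(c1ccccc1)C(C)(C)C)CC[C@]1(C)CC[C@@H]([C@@H](C)CO[Si](C)(C)C(C)(C)C)OO1
F11 | step 19 | (2S)-2-[(3S,6S)-6-{(3R)-3-[(tert-butyldiphenylsilyl)oxy]-4-methylidene-6-(2,6,6-trimethylcyclohex-1-en-1-yl)hexyl}-6-methyl-1,2-dioxan-3-yl]propan-1-ol | C=C(CCC1=C(C)CCCC1(C)C)[C@H](O[Si](c1ccccc1)(c1ccccc1)C(C)(C)C)CC[C@]1(C)CC[C@@H]([C@@H](C)CO)OO1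
F12 | step 19 | (2R)-2-[(3S,6S)-6-{(3R)-3-[(tert-butyldiphenylsilyl)oxy]-4-methylidene-6-(2,6,6-trimethylcyclohex-1-en-1-yl)hexyl}-6-methyl-1,2-dioxan-3-yl]propanoic acid | C=C(CCC1=C(C)CCCC1(C)C)[C@H](O[Si](c1ccccc1)(c1ccccc1)C(C)(C)C)CC[C@]1(C)CC[C@@H]([C@@H](C)C(=O)O)OO1
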